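**Retrosynthetic overview**
1. Feature used: guaiane numbering applies, with ring atoms C1, C5, C6, C7, C8, C9, C10 in the cycloheptane. The oxygen-bearing carbons C6 and C9 flank the C7-C8 edge in a 1,4 relation, as do the alpha carbons of a furan carrying C11-C12 on its position 3, and C5-C1-C10, oxygenated at the middle carbon, is an oxyallyl unit. C6-O is trans to C9-O although the C6/C7 lactone is cis-fused, so one bridging oxygen can stay on C9 if the C12 carboxyl expels it from C6 with inversion.
2. Late disconnections: the C4 silyl ether, then the lactone C6-O bond, which leads back to an 8-oxabicyclo[3.2.1]octane with an endo acrylate arm on C7.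
3. Middle: the C2 ketone comes from a C2-C3 alkyne through a spiro alkylidene carbonate (CO2). C13 comes from Mannich methylenation at C11, C1-C2 from acetylide addition, the C5 ester from SN2 inversion of an alpha-keto triflate, and C7-H from exo hydrogenation.
4. Key disconnection: C5-C6 and C9-C10, by a catalytic enantioselective (4+3) cycloaddition of tert-butyl furan-3-ylacetate with a 1-benzyloxy-2-silyloxy-3-methylallyl cation.
5. Ring order: the cycloheptane first (as the oxygen-bridged bicycle), then the short-lived spiro carbonate ring, and the alpha-methylene lactone last, formed in the event that opens the bridge.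

Key step: step 5

Remark on conventions: guaiane numbering is used for all intermediates (C2 ketone, C3 CH2, C4 carbinol, C11/C12/C13 lactone carbons). In the bicycles, exo or axial at C5/C10 means syn to the bridge oxygen. Endo, or equatorial at C5/C10, means anti to it. In this numbering the target is 1S,4R,5S,6R,7S,9R,10S with an (R)-2-methylbutanoate.
Assumption: the sense of induction of the squaramide catalyst with this pair of partners cannot be known in advance. The catalyst enantiomer that delivers the cycloadduct as drawn is used, and both enantiomers are accessible. The catalyst, called SQ below, is a squaramide. One nitrogen carries 3,5-bis(trifluoromethyl)phenyl and the other carries the tert-leucine amide of a 2-arylpyrrolidine.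

**Step 1**
Reactants: 1 2-(furan-3-yl)acetic acid
Product: 2 tert-butyl 2-(furan-3-yl)acetate
Conditions: Boc2O (1.5 equiv), DMAP (0.2 equiv), t-BuOH, 30 °C
Reagents that add atoms: tert-butanol CC(C)(C)O; di-tert-butyl dicarbonate CC(C)(C)OC(=O)OC(=O)OC(C)(C)C (activator and alternative source of the tert-butoxy group)
Why: DMAP-catalysed esterification through the mixed carbonic anhydride runs without acid, so the furan survives, and the tert-butyl ester resists the later bases and nucleophiles yet leaves as isobutene in step 15.

**Step 2**
Reactants: 3 1-hydroxybutan-2-one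
Product: 4 2-oxobutanal (kept in solution)
Conditions: IBX (1.3 equiv), EtOAc, 75 °C; filter
Reagents that add atoms: none
Why: IBX oxidation of the primary carbinol of an alpha-ketol stops at the keto aldehyde without C-C cleavage, and the spent iodine reagent is filtered off so that the volatile, easily hydrated product need not be isolated.

**Step 3**
Reactants: 4 2-oxobutanal
Product: 5 1,1-bis(benzyloxy)butan-2-one
Conditions: BnOH (2.2 equiv) added to the filtrate, concentrate; p-TsOH·H2O (2 mol %), toluene, Dean-Stark, reflux
Reagents that add atoms: benzyl alcohol OCc1ccccc1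
Why: Acid-catalysed acetalisation with azeotropic removal of water occurs at the far more electrophilic aldehyde carbon, while a second acetal at the neighbouring ketone is disfavoured sterically and electronically.

**Step 4**
Reactants: 5 1,1-bis(benzyloxy)butan-2-one
Product: 6 (Z)-1,1-bis(benzyloxy)-2-(triethylsilyloxy)but-2-ene
Conditions: Et3SiOTf (1.2 equiv), Et3N (1.5 equiv), CH2Cl2, 0 °C
Reagents that add atoms: triethylsilyl triflate CC[Si](CC)(CC)OS(=O)(=O)C(F)(F)F
Why: Soft enolisation (silyl triflate plus tertiary amine) removes a proton from the CH2 flank, and the Z enol silane is favoured because it keeps the methyl group away from the bulky dibenzyloxymethyl group.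

**Step 5**
Reactants: 2 tert-butyl 2-(furan-3-yl)acetate; 6 (Z)-1,1-bis(benzyloxy)-2-(triethylsilyloxy)but-2-ene
Product: 7 tert-butyl 2-(4-benzyloxy-2-methyl-3-oxo-8-oxabicyclo[3.2.1]oct-6-en-6-yl)acetate, C5 benzyloxy and C10 methyl both equatorial
Conditions: Et3SiOTf (10 mol %), SQ (12 mol %), 2 (1.5 equiv), Et2O, -78 °C
Reagents that add atoms: none
Why: Et3SiOTf strips one benzyloxy group from 6 as its silyl ether and leaves a 1-benzyloxy-2-silyloxy-3-methylallyl cation paired with squaramide-bound triflate; furan C2 of 2 bonds to the acetal-derived carbon (C5-C6), the surviving enol silane carbon then bonds to the furan-derived oxocarbenium carbon (C10-C9), and the silyl group returns to triflate. The closest known reaction is the silyl-triflate-triggered (4+3) cycloaddition of furans with alkoxy-substituted silyloxyallyl cations from alpha-keto acetal enol silanes, in its enantioselective variant co-catalysed by a chiral hydrogen-bond donor, so the reaction type is established and only this pairing of substituents is untried. The cycloheptene ring, and with it the 8-oxabicyclo[3.2.1]octene, closes by a stepwise (4+3) annulation whose ring-forming event is a 7-(enolendo)-exo-trig Mukaiyama-type attack in the compact arrangement. C6 and C9 are tied cis by the oxygen bridge, the equatorial C10 methyl follows from the Z enol silane and the equatorial C5 benzyloxy group from the outward (W-shaped) geometry of the cation, and the absolute sense of all four centres comes from the chiral anion-binding catalyst, which leaves one face of the cation open. The step needs head-to-head orientation, one diastereomeric mode and one enantioface: the first rests on the alkyl-type arm making the adjacent furan alpha carbon the more nucleophilic one while the oxocarbenium end of the cation is the more electrophilic one, the second on the defined geometry of 6, the third on the catalyst, and the bulky, weakly basic tert-butyl ester keeps the arm from tying up the silyl Lewis acid.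

**Step 6**
Reactants: 7 cycloadduct
Product: 8 saturated bicyclic alpha-ketol (tert-butyl acetate arm endo on C7, C5-OH and C10-CH3 equatorial)
Conditions: H2 (1 atm), Pd/C (10 wt %), EtOAc-EtOH, rt
Reagents that add atoms: none
Why: Heterogeneous hydrogenation reaches C7=C8 only from the exo face syn to the bridge oxygen, which pushes the arm endo and sets C7, and the same catalyst hydrogenolyses the benzyl ether without reducing the ketone.

**Step 7**
Reactants: 8 saturated bicyclic alpha-ketol
Product: 9 equatorial C5 triflate of 8
Conditions: Tf2O (1.3 equiv), pyridine (3 equiv), CH2Cl2, -20 to 0 °C; used at once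
Reagents that add atoms: triflic anhydride O=S(=O)(OS(=O)(=O)C(F)(F)F)C(F)(F)F
Why: O-Sulfonylation leaves the C5-O bond and its configuration untouched and provides a leaving group that can be displaced below room temperature.

**Step 8**
Reactants: 9 equatorial C5 triflate; 10 (R)-2-methylbutanoic acid
Product: 12 bicyclic ketone bearing the axial C5 (R)-2-methylbutanoate, via cesium carboxylate 11 (not isolated)
Conditions: 10 (1.5 equiv), Cs2CO3 (0.75 equiv), MeOH, evaporate and dry; then 9, 18-crown-6, toluene, 0 °C to rt
Reagents that add atoms: none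
Why: SN2 displacement of an alpha-keto triflate by a carboxylate is accelerated by the neighbouring carbonyl, the nucleophile enters on the open exo side anti to the equatorial leaving group and inverts C5 to the axial ester, E2 loss is barred because the only beta hydrogen sits on bridgehead C6, and the new equatorial C5-H lies near the carbonyl plane and is slow to enolise.

**Step 9**
Reactants: 13 (R)-but-3-yn-2-ol
Product: 14 (R)-but-3-yn-2-ol tert-butyldiphenylsilyl ether
Conditions: TBDPSCl (1.1 equiv), imidazole (2 equiv), DMF, 0 °C to rt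
Reagents that add atoms: tert-butyl(chloro)diphenylsilane CC(C)(C)[Si](Cl)(c1ccccc1)c1ccccc1
Why: Standard O-silylation does not touch the stereocentre, and this silyl group withstands n-BuLi, LiN(i-Pr)2, DBU and Me3SiOTf.

**Step 10**
Reactants: 12 bicyclic ketone; 14 silyl-protected alkyne
Product: 17 tertiary propargylic alcohol (C1-OH endo/axial; alkynyl group exo), via lithium acetylide 15 (not isolated), via dichlorocerium acetylide 16 (not isolated)
Conditions: 14 (1.5 equiv), n-BuLi, THF, -78 °C; anhydrous CeCl3, THF, -78 °C; then 12, -78 °C; aq NH4Cl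
Reagents that add atoms: none
Why: Organocerium 1,2-addition: the weakly basic cerium acetylide adds to the ketone faster than it enolises it or attacks either ester, and the slim nucleophile comes from the exo face because the endo face is walled off by the C7-C8 bridge and its endo arm, which sets C1 with its hydroxyl trans-diaxial to the C5 ester so that no acyl shift can follow.

**Step 11**
Reactants: 17 tertiary propargylic alcohol
Product: 18 C11 dimethylaminomethyl derivative (Mannich base, epimers at C11)
Conditions: LiN(i-Pr)2 (2.1 equiv), THF, -78 °C; dimethylmethyleneammonium iodide (3 equiv), -78 to -30 °C; H2O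
Reagents that add atoms: dimethylmethyleneammonium iodide C[N+](C)=C.[I-]
Why: Mannich aminomethylation of a kinetic ester enolate: the first equivalent of base takes the hydroxyl proton and the second the secondary C11-H2 in preference to the tertiary alpha C-H of the 2-methylbutanoate (the kinetic bias known from regioselective enolisation), base is kept to 2.1 equivalents for that reason, excess iminium salt turns any enolised 2-methylbutanoate into a separable quaternary by-product instead of the epimeric ester, and the new C11 centre is erased in step 12.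

**Step 12**
Reactants: 18 Mannich base
Product: 20 tert-butyl acrylate (C11=C13 in place), via methiodide 19 (not isolated)
Conditions: MeI (5 equiv), THF, rt; then DBU (1.5 equiv), CH2Cl2, 0 °C to rt
Reagents that add atoms: iodomethane CI (its methyl group stays only in 19 and leaves with the amine)
Why: Exhaustive N-methylation followed by base-induced beta-elimination of trimethylamine (Hofmann-type, E1cB) is the classical second half of the Mannich methylenation and needs only DBU, to which the esters, the alkyne and the silyl ether are inert.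

**Step 13**
Reactants: 20 tert-butyl acrylate
Product: 21 spiro (Z)-alkylidene cyclic carbonate (O on C1 and C2)
Conditions: AgOAc (10 mol %), DBU (1 equiv), CO2 (1.0 MPa), toluene, rt
Reagents that add atoms: carbon dioxide O=C=O
Why: Silver-catalysed carboxylative cyclisation of a tertiary propargylic alcohol: the DBU-assisted carbonate adds anti to the AgOAc-activated triple bond in the 5-exo-dig mode, so oxygen reaches C2 only and the Z alkene results, with C1 and C4 untouched.

**Step 14**
Reactants: 21 spiro alkylidene carbonate
Product: 22 bridged alpha-hydroxy ketone (C1-OH, C2=O)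
Conditions: H2O (10 equiv), DBU (10 mol %), MeCN, rt
Reagents that add atoms: none
Why: Base-catalysed hydrolysis of an enol carbonate: water attacks the carbonate carbonyl, the enolate departs as the better leaving group and becomes the C2 ketone, and the carbonic half-ester left on the tertiary oxygen loses CO2, under conditions that leave the hindered esters and the acrylate alone.

**Step 15**
Reactants: 22 bridged alpha-hydroxy ketone
Product: 25 C4 tert-butyldiphenylsilyl ether of the target, via bis-silylated bridged ester 23 (not isolated), via lactone bis-trimethylsilyl ether 24 (not isolated)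
Conditions: Me3SiOTf (4 equiv), 2,6-di-tert-butyl-4-methylpyridine (2.5 equiv), CH2Cl2, -20 °C to rt; then citric acid, MeOH-H2O, 0 °C
Reagents that add atoms: trimethylsilyl triflate C[Si](C)(C)OS(=O)(=O)C(F)(F)F (its silyl groups stay only in 23 and 24 and are removed in the work-up)
Why: Proposed new method: Me3SiOTf converts the tert-butyl ester into the silyl ester with loss of isobutene and caps C1-OH (which also blocks an acyloin shift), then silylates the bridge oxygen reversibly; the carbonyl oxygen of the endo C12 silyl ester is held almost on the backside axis of the C6-O bond and attacks C6 in a 5-exo-tet SN2 with inversion while the bridge oxygen stays on C9, giving the cis lactone trans to C9-O; the axial C5 ester is gauche to the breaking bond and cannot participate, C9 has no internal nucleophile behind it, the hindered pyridine cannot act as an outside nucleophile, and silyl transfer from a carboxyl to an alkoxide oxygen together with relief of the crowded endo pocket supplies the driving force; the closest known reaction types are the acid-induced heterolysis of oxa-bridges with participation of endo acyl groups and the silyl-triflate-promoted ring opening of tetrahydrofurans by external nucleophiles.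

**Step 16**
Reactants: 25 C4 silyl ether of the target
Product: 26 target CNP0291806.5
Conditions: HF·pyridine, pyridine, THF, 0 °C to rt
Reagents that add atoms: none
Why: Acidic fluoride cleaves the Si-O bond without the basic conditions that would provoke retro-aldol or beta-elimination of the beta-hydroxy ketone or conjugate addition to the alpha-methylene lactone, and no stereocentre is involved.

**Compound list**
1 | 2-(furan-3-yl)acetic acid | OC(=O)Cc1ccoc1 | starting material
2 | tert-butyl 2-(furan-3-yl)acetate | CC(C)(C)OC(=O)Cc1ccoc1 | intermediate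
3 | 1-hydroxybutan-2-one | CCC(=O)CO | starting material
4 | 2-oxobutanal | CCC(=O)C=O | intermediate
5 | 1,1-bis(benzyloxy)butan-2-one | CCC(=O)C(OCc1ccccc1)OCc1ccccc1 | intermediate
6 | (Z)-1,1-bis(benzyloxy)-2-(triethylsilyloxy)but-2-ene | C/C=C(\O[Si](CC)(CC)CC)C(OCc1ccccc1)OCc1ccccc1 | intermediate
7 | (4+3) cycloadduct, 8-oxabicyclo[3.2.1]oct-6-en-3-one with equatorial C5-OBn and C10-CH3 | O1[C@H]2C(CC(=O)OC(C)(C)C)=C[C@@H]1[C@H](C)C(=O)[C@@H]2OCc1ccccc1 | intermediate
8 | saturated bicyclic alpha-ketol, arm endo | O1[C@H]2[C@H](CC(=O)OC(C)(C)C)C[C@@H]1[C@H](C)C(=O)[C@@H]2O | intermediate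
9 | equatorial C5 triflate | O1[C@H]2[C@H](CC(=O)OC(C)(C)C)C[C@@H]1[C@H](C)C(=O)[C@@H]2OS(=O)(=O)C(F)(F)F | intermediate
10 | (R)-2-methylbutanoic acid | OC(=O)[C@H](C)CC | starting material
11 | cesium (R)-2-methylbutanoate | [Cs+].[O-]C(=O)[C@H](C)CC | intermediate
12 | bicyclic ketone with axial C5 (R)-2-methylbutanoate | O1[C@H]2[C@H](CC(=O)OC(C)(C)C)C[C@@H]1[C@H](C)C(=O)[C@H]2OC(=O)[C@H](C)CC | intermediate
13 | (R)-but-3-yn-2-ol | C#C[C@@H](C)O | starting material
14 | (R)-but-3-yn-2-ol tert-butyldiphenylsilyl ether | C#C[C@@H](C)O[Si](c1ccccc1)(c1ccccc1)C(C)(C)C | intermediate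
15 | lithium acetylide of 14 | [Li]C#C[C@@H](C)O[Si](c1ccccc1)(c1ccccc1)C(C)(C)C | intermediate
16 | dichlorocerium acetylide of 14 | Cl[Ce](Cl)C#C[C@@H](C)O[Si](c1ccccc1)(c1ccccc1)C(C)(C)C | intermediate
17 | tertiary propargylic alcohol | O1[C@H]2[C@H](CC(=O)OC(C)(C)C)C[C@@H]1[C@H](C)[C@@](O)(C#C[C@@H](C)O[Si](c3ccccc3)(c3ccccc3)C(C)(C)C)[C@H]2OC(=O)[C@H](C)CC | intermediate
18 | C11 Mannich base (C11 epimers) | O1[C@H]2[C@H](C(CN(C)C)C(=O)OC(C)(C)C)C[C@@H]1[C@H](C)[C@@](O)(C#C[C@@H](C)O[Si](c3ccccc3)(c3ccccc3)C(C)(C)C)[C@H]2OC(=O)[C@H](C)CC | intermediate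
19 | methiodide of 18 | O1[C@H]2[C@H](C(C[N+](C)(C)C)C(=O)OC(C)(C)C)C[C@@H]1[C@H](C)[C@@](O)(C#C[C@@H](C)O[Si](c3ccccc3)(c3ccccc3)C(C)(C)C)[C@H]2OC(=O)[C@H](C)CC.[I-] | intermediate
20 | tert-butyl acrylate | O1[C@H]2[C@H](C(=C)C(=O)OC(C)(C)C)C[C@@H]1[C@H](C)[C@@](O)(C#C[C@@H](C)O[Si](c3ccccc3)(c3ccccc3)C(C)(C)C)[C@H]2OC(=O)[C@H](C)CC | intermediate
21 | spiro (Z)-alkylidene cyclic carbonate | O1[C@H]2[C@H](C(=C)C(=O)OC(C)(C)C)C[C@@H]1[C@H](C)[C@@](O3)(C(/OC3=O)=C/[C@@H](C)O[Si](c4ccccc4)(c4ccccc4)C(C)(C)C)[C@H]2OC(=O)[C@H](C)CC | intermediate
22 | bridged alpha-hydroxy ketone | O1[C@H]2[C@H](C(=C)C(=O)OC(C)(C)C)C[C@@H]1[C@H](C)[C@@](O)(C(=O)C[C@@H](C)O[Si](c3ccccc3)(c3ccccc3)C(C)(C)C)[C@H]2OC(=O)[C@H](C)CC | intermediate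
23 | bridged trimethylsilyl acrylate, C1-OSiMe3 | O1[C@H]2[C@H](C(=C)C(=O)O[Si](C)(C)C)C[C@@H]1[C@H](C)[C@@](O[Si](C)(C)C)(C(=O)C[C@@H](C)O[Si](c3ccccc3)(c3ccccc3)C(C)(C)C)[C@H]2OC(=O)[C@H](C)CC | intermediate
24 | alpha-methylene lactone, C1 and C9 trimethylsilyl ethers | C=C1C(=O)O[C@@H]2[C@H]1C[C@@H](O[Si](C)(C)C)[C@H](C)[C@@](O[Si](C)(C)C)(C(=O)C[C@@H](C)O[Si](c3ccccc3)(c3ccccc3)C(C)(C)C)[C@H]2OC(=O)[C@H](C)CC | intermediate
25 | C4 tert-butyldiphenylsilyl ether of the target | C=C1C(=O)O[C@@H]2[C@H]1C[C@@H](O)[C@H](C)[C@@](O)(C(=O)C[C@@H](C)O[Si](c3ccccc3)(c3ccccc3)C(C)(C)C)[C@H]2OC(=O)[C@H](C)CC | intermediate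
26 | CNP0291806.5 | C=C1C(=O)O[C@@H]2[C@H]1C[C@@H](O)[C@H](C)[C@@](O)(C(=O)C[C@@H](C)O)[C@H]2OC(=O)[C@H](C)CC | target

**Step count**
Total: 16 steps. Longest linear sequence: 14 steps (from 3 through steps 2-8 and 10-16).

**Steps most likely to fail**

Step 15 (bridge-to-lactone transposition).
- What may go wrong: the silylated bridge may resist displacement at the electron-poor, hindered C6. Acid-driven side processes may also outrun the backside attack, namely opening at C9 by an outside nucleophile, loss of silanol across C3-C4, or an acyloin shift if C1-OH stays free.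
- Fallback, from 22 back to 25, with known reaction types only: the ether is opened by an external nucleophile and C6 is then inverted through a sulfonate.
- Me2BBr (CH2Cl2, -78 to 0 °C) cleaves cyclic ethers by SN2 attack of bromide. Here the less hindered C9 should be attacked from the endo side, giving bromohydrin F1 with C6-O retained and C9 inverted.
- MsCl and Et3N give mesylate F2, and CF3CO2H removes the tert-butyl group to give acid F3. With the C6 oxygen blocked as a sulfonate, no trans lactone can form by simple esterification.
- Cs2CO3 in DMF closes the cis lactone by intramolecular carboxylate SN2 with inversion at C6, giving bromolactone F4.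
- HCO2Cs in DMF replaces bromide with a second inversion at C9 (net retention), giving formate F5.
- KHCO3 in aqueous methanol at 0 °C removes the formyl group selectively and delivers 25.

Step 5 ((4+3) cycloaddition).
- What may go wrong: steric clash between the arm and the benzyloxy terminus may erode the head-to-head orientation. Enantioface control may also drop, since a methyl-terminated cation and a 3-substituted furan have not been paired under this catalyst.
- Fallback, from 4 back to 8: catalyst control is replaced by a covalently bound auxiliary, so that stereo- and regioisomers become separable diastereomers.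
- HC(OMe)3, MeOH and p-TsOH convert 4 into 1,1-dimethoxybutan-2-one F6.
- Acid-catalysed exchange with one equivalent of (R)-1-phenylethanol, with removal of methanol, gives the mixed methyl 1-phenylethyl acetal F7.
- Et3SiOTf and Et3N give the Z enol silane F8.
- Catalytic Me3SiOTf in CH2Cl2 at -95 °C ionises the methoxy group preferentially, and the chiral cation is trapped by 2 to give the 1-phenylethoxy cycloadduct F9.
- H2 over Pd/C saturates C7=C8 and hydrogenolyses the auxiliary, giving 8.
- Should the auxiliary induce the opposite sense, (S)-1-phenylethanol is used.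

Step 11 (aminomethylation at C11).
- What may go wrong: competitive enolisation of the 2-methylbutanoate would cost material. If proton transfer intervenes, its stereocentre would be scrambled.
- Fallback, from 9 back to 20: the chiral acyl group is attached only after the strong-base step.
- Bu4NNO2 in toluene displaces the triflate with inversion. The nitrite ester F10 hydrolyses on work-up to the axial ketol F11.
- Et3SiCl and imidazole give the triethylsilyl ether F12, and reagent 16 adds from the exo face to give propargylic alcohol F13.
- The operations of steps 11 and 12 then give Mannich base F14 and, through methiodide F15, acrylate F16. At this stage no epimerisable ester is present.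
- Buffered HF·pyridine at 0 °C removes only the triethylsilyl group, giving the C5 alcohol F17.
- Steglich esterification of the secondary hydroxyl with 10 (DCC, DMAP, CH2Cl2) gives 20.

**Further compounds**
F1 | step 15 | bromohydrin (C6-OH retained, C9-Br inverted) | O[C@H]1[C@H](C(=C)C(=O)OC(C)(C)C)C[C@H](Br)[C@H](C)[C@@](O)(C(=O)C[C@@H](C)O[Si](c2ccccc2)(c2ccccc2)C(C)(C)C)[C@H]1OC(=O)[C@H](C)CC
F2 | step 15 | C6 mesylate | CS(=O)(=O)O[C@H]1[C@H](C(=C)C(=O)OC(C)(C)C)C[C@H](Br)[C@H](C)[C@@](O)(C(=O)C[C@@H](C)O[Si](c2ccccc2)(c2ccccc2)C(C)(C)C)[C@H]1OC(=O)[C@H](C)CC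
F3 | step 15 | acrylic acid with C6 mesylate | CS(=O)(=O)O[C@H]1[C@H](C(=C)C(=O)O)C[C@H](Br)[C@H](C)[C@@](O)(C(=O)C[C@@H](C)O[Si](c2ccccc2)(c2ccccc2)C(C)(C)C)[C@H]1OC(=O)[C@H](C)CC
F4 | step 15 | C9 bromolactone | C=C1C(=O)O[C@@H]2[C@H]1C[C@H](Br)[C@H](C)[C@@](O)(C(=O)C[C@@H](C)O[Si](c3ccccc3)(c3ccccc3)C(C)(C)C)[C@H]2OC(=O)[C@H](C)CC
F5 | step 15 | C9 formate | C=C1C(=O)O[C@@H]2[C@H]1C[C@@H](OC=O)[C@H](C)[C@@](O)(C(=O)C[C@@H](C)O[Si](c3ccccc3)(c3ccccc3)C(C)(C)C)[C@H]2OC(=O)[C@H](C)CC
F6 | step 5 | 1,1-dimethoxybutan-2-one | CCC(=O)C(OC)OC
F7 | step 5 | 1-methoxy-1-[(R)-1-phenylethoxy]butan-2-one | CCC(=O)C(OC)O[C@H](C)c1ccccc1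
F8 | step 5 | Z triethylsilyl enol ether of F7 | C/C=C(\O[Si](CC)(CC)CC)C(OC)O[C@H](C)c1ccccc1
F9 | step 5 | cycloadduct with equatorial (R)-1-phenylethoxy group | O1[C@H]2C(CC(=O)OC(C)(C)C)=C[C@@H]1[C@H](C)C(=O)[C@@H]2O[C@H](C)c1ccccc1
F10 | step 11 | axial C5 nitrite ester | O1[C@H]2[C@H](CC(=O)OC(C)(C)C)C[C@@H]1[C@H](C)C(=O)[C@H]2ON=O
F11 | step 11 | axial C5 ketol | O1[C@H]2[C@H](CC(=O)OC(C)(C)C)C[C@@H]1[C@H](C)C(=O)[C@H]2O
F12 | step 11 | axial C5 triethylsilyl ether | O1[C@H]2[C@H](CC(=O)OC(C)(C)C)C[C@@H]1[C@H](C)C(=O)[C@H]2O[Si](CC)(CC)CC
F13 | step 11 | propargylic alcohol with C5-OSiEt3 | O1[C@H]2[C@H](CC(=O)OC(C)(C)C)C[C@@H]1[C@H](C)[C@@](O)(C#C[C@@H](C)O[Si](c3ccccc3)(c3ccccc3)C(C)(C)C)[C@H]2O[Si](CC)(CC)CC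
F14 | step 11 | Mannich base with C5-OSiEt3 | O1[C@H]2[C@H](C(CN(C)C)C(=O)OC(C)(C)C)C[C@@H]1[C@H](C)[C@@](O)(C#C[C@@H](C)O[Si](c3ccccc3)(c3ccccc3)C(C)(C)C)[C@H]2O[Si](CC)(CC)CC
F15 | step 11 | methiodide of F14 | O1[C@H]2[C@H](C(C[N+](C)(C)C)C(=O)OC(C)(C)C)C[C@@H]1[C@H](C)[C@@](O)(C#C[C@@H](C)O[Si](c3ccccc3)(c3ccccc3)C(C)(C)C)[C@H]2O[Si](CC)(CC)CC.[I-]
F16 | step 11 | acrylate with C5-OSiEt3 | O1[C@H]2[C@H](C(=C)C(=O)OC(C)(C)C)C[C@@H]1[C@H](C)[C@@](O)(C#C[C@@H](C)O[Si](c3ccccc3)(c3ccccc3)C(C)(C)C)[C@H]2O[Si](CC)(CC)CC
F17 | step 11 | acrylate with free axial C5-OH | O1[C@H]2[C@H](C(=C)C(=O)OC(C)(C)C)C[C@@H]1[C@H](C)[C@@](O)(C#C[C@@H](C)O[Si](c3ccccc3)(c3ccccc3)C(C)(C)C)[C@H]2O
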